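## Structural features

The target is a daucane-type sesquiterpenoid ester in which a cyclopentane (C1–C5) is trans-fused through the C1–C5 bond to a cycloheptane (C1, C5–C10); C1 is the methyl-bearing quaternary fusion carbon, C2 and C3 are CH2 groups, C4 is the isopropyl carbinol, C5 the fusion CH, C6 the CH carrying the 4-hydroxybenzoate, C7 the ketone, C8 the methyl carbinol, C9 the secondary carbinol and C10 a CH2 group. C1, C4, C5 and C6 form one contiguous cluster of stereocentres and C8/C9 a second pair, separated by the C7 carbonyl. The methyl on C1 and the hydroxyl on C4 are β, whereas the hydrogen on C5, the isopropyl group and the oxygens at C6, C8 and C9 are α. Fragile elements are the tertiary α-ketol at C7/C8 (acyloin shift, retro-aldol), the α-acyloxy ketone (C6 epimerisation, acyl migration), the tertiary C4 carbinol (acid-induced dehydration) and the phenolic ester (base). The real difficulty is the stereocontrolled oxygenation of four consecutive ring carbons (C6–C9) next to a trans fusion flanked by two fully substituted carbons, all relayed from one quaternary centre. The key step exploits the division of the seven-membered ring into a five-carbon unit C7–C6–C5–C1–C10 (a vinylcyclopropane fused to the five-membered ring) and a two-carbon unit C8–C9 with its methyl group (a propyne). After their union, C5=C6 and C8=C9 lie where C5–H/C6–O and C8–O/C9–O are needed, C7 sits between them, and the C4 carbonyl is ready for the isopropyl carbinol. In that cycloadduct CH3 and C10 on C1 flank the enone plane almost symmetrically, so the first stereochemical choice after the cycloaddition is left to a chiral reagent and is then relayed by the substrate.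

## Logic of the disconnections

23 ⇒ 22. The O–CH2Ph bond of the phenol is cut. A free phenol would not survive the organometallic and oxidative steps. The forward step must cleave it under neutral conditions that spare the α-ketol and both esters.

22 ⇒ 21. The C8–O and C9–O bonds are cut together, because two cis α-oxygens correspond to one syn addition to C8=C9. Two stereocentres disappear. The forward step must attack the α face of an electron-poor alkene.

21 ⇒ 20 ⇒ 19. The C7 carbonyl is taken back to CH2. C7 is the ring methylene on the more substituted carbon of C8=C9, which is the position an ene-type selenium oxidation addresses. Removing the ketone removes the C6 epimerisation risk from all earlier steps. The forward step must choose C7 over the C8 methyl and C10.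

19 ⇒ 18. The C4–CH(CH3)2 bond is cut, returning to the C4 carbonyl. At this stage the ring fusion is trans and the 1β-methyl is axial and 1,3 to C4, so addition from the α face is expected. The nucleophile must be non-basic, because 18 is a β-acyloxy ketone.

18 ⇒ 17 ⇒ 15. These are functional-group changes only: C4 ketone from the C4 silyl ether, and C9–H from C9–Si. Both silicon groups had a task (face control at C5=C6, shielding of C8=C9) and are removed together. The acid must not move the C8=C9 alkene.

15 ⇒ 13 + 14. The ester C–O bond at O6 is cut, which detaches the aromatic part as a purchasable acyl donor. In 13 the C6 hydroxyl is the only free one; it is hindered, so an activated acyl donor is required.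

13 ⇒ 11. The C5–H and C6–O bonds are cut as one syn addition across C5=C6, creating both stereocentres at once. The forward step needs α-face attack (ensured by the 4β-silyloxy group and the 1β-methyl) and must leave C8=C9 alone (ensured by its tetrasubstitution and the silyl group).

11 ⇒ 10 ⇒ 9. The O–Si and C4–H bonds are removed to reach the cycloadduct. A temporary C4 carbinol is introduced because 9 offers little facial bias. The reduction must be catalyst-controlled.

9 ⇒ 7 + 8 (key). C7–C8 and C9–C10 are cut, which removes the seven-membered ring and leaves a bicyclic vinylcyclopropane and an alkyne. The forward step must cleave C5–C10 and not C5–C1, orient the alkyne with its methyl carbon at C7, and leave C1 untouched.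

7 ⇒ 6 ⇒ 5. The C1–C10 and C5–C10 bonds of the cyclopropane are cut after returning the ketone to a carbinol. The carbinol oxygen can then deliver the methylene and transfer its configuration to the quaternary C1. A one-step asymmetric methylene transfer to the corresponding 2-vinyl enone would be shorter, but it has no precedent for a tetrasubstituted cyclic enone. The forward step must select the ring alkene over the vinyl group.

5 ⇒ 3 + 4, 3 ⇒ 2, 2 ⇒ 1. The C5–C6 (ring–vinyl) bond is cut as a cross-coupling, the C4–H bond as an enantioselective ketone reduction, and the C5–I bond as an α-iodination. This reaches a commodity enone; the only demand is high enantioselectivity in 2 → 3, since all later stereocentres derive from it.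

## Other disconnections considered

Alternative 1: The cut is C4–C5 inside the five-membered ring. In the forward step Rh2(O2CCPh3)4 converts diazo ester A1 into a carbenoid at C5 that inserts into the C4–H bond next to the silyloxy group, giving cyclopentane A2. In its favour, insertion occurs with retention at C4, so the tertiary ether stereocentre is programmed by a simple secondary carbinol. On this point it is better than the chosen plan, which needs a temporary C4 stereocentre and a late organocerium addition. Against it, the quaternary C1 must already exist enantiopure in an acyclic chain, and the carbenoid can attack the ether oxygen of the side chain (five-membered oxonium ylide) or other C–H bonds. The C5 configuration relative to C1 is not secured either. A2 also contains none of the seven-membered ring: C7, C8 and its methyl must still be added, the ring closed and C6–C9 oxidised. Mechanistically both plans rest on well-understood rhodium chemistry (equal). Structurally and in step count the chosen plan is ahead, because 9 already holds the bicycle with every later oxidation site marked by an alkene.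

Alternative 2: The cuts are C1–CH3 and C5–C6; no ring is formed. In the forward step a copper-catalysed enantioselective conjugate addition of Al(CH3)3 to 3-allylcyclopent-2-enone A3 creates C1, and the aluminium enolate is trapped by ethyl glyoxylate A4 to give hydroxy ester A5. In its favour, C1 is made catalytically in one step from an achiral enone, which is shorter than the relay 2 → 3 → 5 → 6 (better on this point). C6 also arrives oxygenated with C7 as a carboxyl carbon, so the C–H oxidation of step 14 would not be needed (also better). Against it, cyclopentenones are the less selective ring size in such additions, the aldol diastereocontrol at C6 is open, and the β-hydroxy ketone is prone to retro-aldol and dehydration. The seven-membered ring still has to be closed between C7 and the allyl terminus while the C8 methyl and the C8/C9 oxygens are introduced. The alternative reaches its key intermediate faster but is slower afterwards, and C5/C6 are set with less defined control than by a syn hydroboration.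

Alternative 3: The cut is the fusion bond C1–C5, traced back to decalin hydroxy mesylate A6 in which C1 is bonded to the future C6. In the forward step Al(C2H5)3 ionises the sulfonate and C1 migrates anti-periplanar from the carbinol carbon to C5, giving hydroazulenone A7. In its favour, the shift is stereospecific (inversion at C5, retention at C1), so the trans fusion and the C4/C5 relationship follow from substrate geometry. This is better than the chosen plan, where they depend on the facial selectivities of steps 9 and 13. Against it, A6 needs four stereocentres including a monosulfonated 1,2-diol beside a tertiary silyl ether, and the correct ring bond must be aligned for migration. A7 carries its carbonyl at C6, so a reduction to the 6α-alcohol is added. The late oxidation of C7, C8 and C9 is the same as here (equal endgame). Overall it is more secure in fusion stereochemistry but longer before the key step.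

Key step: step 6

Remark on names: bicyclic compounds are named on the bicyclo[5.3.0]decane skeleton with the locants C1–C10 defined above (not von Baeyer locants); β is the face of the C1 methyl group, α the opposite face.

Remark on the structures: the quaternary C1 of 7 already has the configuration of C1 in 23, and none of its four bonds to C2, C5, C10 and CH3 is broken from 7 onwards.

Assumption: 4, 8, 14 and both enantiomers of 2-methyl-CBS-oxazaborolidine (C18H20BNO) are purchased.

## Route

Step 1
Reactants: 1 3-methylcyclopent-2-en-1-one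
Product: 2 2-iodo-3-methylcyclopent-2-en-1-one
Conditions: I2 (1.5 equiv), pyridine/CH2Cl2 (1:1), 0 °C to rt
Reagents that add atoms: iodine, II
Why: Amine-mediated α-iodination of an enone (conjugate addition of pyridine, iodination of the enolate, elimination); the iodide is the handle for attaching the future C6–C7 vinyl group.

Step 2
Reactants: 2 2-iodo-3-methylcyclopent-2-en-1-one
Product: 3 (R)-2-iodo-3-methylcyclopent-2-en-1-ol
Conditions: (S)-2-methyl-CBS-oxazaborolidine (C18H20BNO, 0.2 equiv), BH3·SMe2 (0.7 equiv), THF, 0 °C; MeOH quench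
Reagents that add atoms: none
Why: Corey–Bakshi–Shibata reduction of an α-halo cycloalkenone, a standard substrate class; the iodoalkenyl carbon acts as the large flank and the CH2 as the small one, so the (S)-catalyst should give the (R)-carbinol.

Step 3
Reactants: 3 (R)-2-iodo-3-methylcyclopent-2-en-1-ol; 4 potassium vinyltrifluoroborate
Product: 5 (R)-3-methyl-2-vinylcyclopent-2-en-1-ol
Conditions: PdCl2(dppf) (5 mol%), Cs2CO3 (3 equiv), THF/H2O (10:1), 70 °C
Reagents that add atoms: none
Why: Suzuki–Miyaura coupling of an alkenyl iodide with a vinyltrifluoroborate; the carbinol centre is not involved, and coupling at the alcohol oxidation level avoids a dimerisation-prone 2-vinyl enone.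

Step 4
Reactants: 5 (R)-3-methyl-2-vinylcyclopent-2-en-1-ol
Product: 6 (1R,2R,5R)-5-methyl-1-vinylbicyclo[3.1.0]hexan-2-ol
Conditions: Et2Zn (2.2 equiv), CH2I2 (2.2 equiv), CH2Cl2, −20 to 0 °C; pyridine then aq. NaHCO3
Reagents that add atoms: diiodomethane, ICI
Why: Hydroxyl-directed Simmons–Smith cyclopropanation (Furukawa variant); the zinc alkoxide delivers CH2 to the adjacent electron-rich ring alkene syn to oxygen and leaves the remote vinyl group, so the carbinol configuration fixes both bridgeheads (future C1 and C5).

Step 5
Reactants: 6 (1R,2R,5R)-5-methyl-1-vinylbicyclo[3.1.0]hexan-2-ol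
Product: 7 (1R,5R)-5-methyl-1-vinylbicyclo[3.1.0]hexan-2-one
Conditions: Dess–Martin periodinane (1.3 equiv), NaHCO3, CH2Cl2, 0 °C to rt
Reagents that add atoms: none
Why: Buffered hypervalent-iodine oxidation of a secondary alcohol; the non-acidic medium avoids cyclopropylcarbinyl ionisation, and the bridgehead stereocentres are untouched.

Step 6
Reactants: 7 (1R,5R)-5-methyl-1-vinylbicyclo[3.1.0]hexan-2-one; 8 1-(trimethylsilyl)propyne
Product: 9 (3aR)-3a,6-dimethyl-5-(trimethylsilyl)-3,3a,4,7-tetrahydroazulen-1(2H)-one
Conditions: [Rh(CO)2Cl]2 (5 mol%), 8 (3 equiv), 1,2-dichloroethane, 80 °C, sealed tube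
Reagents that add atoms: none
Why: Monovalent rhodium binds the vinyl group of 7 in its s-cis rotamer and inserts into the cyclopropane bond C5–C10, giving a six-membered rhodacycle with a Rh–C10 σ bond and an η3-allyl over C5–C6–C7 that is conjugated to the C4 carbonyl. Alkyne 8 then inserts into the Rh–C7 bond (forming C7–C8), and reductive elimination between the alkenyl carbon C9 and the alkyl carbon C10 forms C9–C10 and releases the catalyst. The closest known reaction type is the rhodium-catalysed intermolecular (5+2) cycloaddition of 1-substituted vinylcyclopropanes with alkynes; here the ring carbons on C5 play the role of the 1-substituent that populates the reactive rotamer. The seven-membered ring is closed as a formal (5+2) annulation onto the existing five-membered ring, through metallacycle insertion and reductive elimination, not through a polar or radical cyclisation. No stereocentre is created, and the quaternary C1 keeps its configuration because none of its bonds to C2, C5, C10 or CH3 is broken. Cleavage of C5–C10 in preference to C5–C1 is secured by the lower substitution of C10 (CH2 against a quaternary carbon), and the quaternary C1 offers no β-hydrogen for premature β-hydride elimination. The orientation of the alkyne is secured by the trimethylsilyl group, which stays on the rhodium-bound carbon during insertion and therefore ends at C9, leaving the methyl-bearing carbon at C8 bonded to C7. Base is excluded because the C7 hydrogens of 9 are doubly allylic and γ to the ketone.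

Step 7
Reactants: 9 (3aR)-3a,6-dimethyl-5-(trimethylsilyl)-3,3a,4,7-tetrahydroazulen-1(2H)-one
Product: 10 (1S,3aR)-3a,6-dimethyl-5-(trimethylsilyl)-1,2,3,3a,4,7-hexahydroazulen-1-ol
Conditions: (R)-2-methyl-CBS-oxazaborolidine (C18H20BNO, 0.2 equiv), BH3·SMe2 (0.7 equiv), THF, −30 °C; MeOH quench
Reagents that add atoms: none
Why: Corey–Bakshi–Shibata 1,2-reduction of an α-alkylidene ketone; CH3 and C10 on C1 lie on either side of the enone plane, so the catalyst decides, and with C5 as the large and C3 as the small flank the (R)-catalyst should deliver hydride to the α face to give the 4β-alcohol (4S).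

Step 8
Reactants: 10 (1S,3aR)-3a,6-dimethyl-5-(trimethylsilyl)-1,2,3,3a,4,7-hexahydroazulen-1-ol
Product: 11 4β-(triethylsilyloxy)-1β,8-dimethyl-9-(trimethylsilyl)bicyclo[5.3.0]deca-5,8-diene
Conditions: Et3SiCl (1.5 equiv), imidazole (3 equiv), DMF, 0 °C to rt
Reagents that add atoms: chlorotriethylsilane, CC[Si](Cl)(CC)CC
Why: Standard silylation of a secondary allylic alcohol; the ether protects O4 and adds a second large β substituent next to C5.

Step 9
Reactants: 11 4β-(triethylsilyloxy)-1β,8-dimethyl-9-(trimethylsilyl)bicyclo[5.3.0]deca-5,8-diene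
Product: 13 4β-(triethylsilyloxy)-1β,8-dimethyl-9-(trimethylsilyl)-5αH-bicyclo[5.3.0]dec-8-en-6α-ol, via C6α-borane 12 (not isolated)
Conditions: BH3·THF (3 equiv), THF, 0 °C to rt; then 3 M NaOH, 30% H2O2, 0 °C to rt
Reagents that add atoms: hydrogen peroxide, OO
Why: Hydroboration–oxidation; boron goes to C6 because C5 is fully substituted, syn addition occurs on the α face (the β face carries the silyloxy group on C4 and the methyl on C1, the α face only C4–H and ring CH2), so 5α-H and 6α-O are set together with a trans fusion; the tetrasubstituted vinylsilane should not react, and oxidation proceeds with retention.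

Step 10
Reactants: 13 4β-(triethylsilyloxy)-1β,8-dimethyl-9-(trimethylsilyl)-5αH-bicyclo[5.3.0]dec-8-en-6α-ol; 14 4-(benzyloxy)benzoyl chloride
Product: 15 6α-[4-(benzyloxy)benzoyloxy]-4β-(triethylsilyloxy)-1β,8-dimethyl-9-(trimethylsilyl)-5αH-bicyclo[5.3.0]dec-8-ene
Conditions: pyridine (5 equiv), 4-(dimethylamino)pyridine (0.2 equiv), CH2Cl2, 0 °C to rt
Reagents that add atoms: none
Why: Nucleophile-catalysed acylation of the only free hydroxyl; no stereocentre is affected, and the benzyl ether masks the phenol until the last step.

Step 11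
Reactants: 15 6α-[4-(benzyloxy)benzoyloxy]-4β-(triethylsilyloxy)-1β,8-dimethyl-9-(trimethylsilyl)-5αH-bicyclo[5.3.0]dec-8-ene
Product: 17 6α-[4-(benzyloxy)benzoyloxy]-1β,8-dimethyl-5αH-bicyclo[5.3.0]dec-8-en-4β-ol, via 9-silyl 4β-alcohol 16 (not isolated)
Conditions: CF3CO2H (10 equiv), CH2Cl2 containing 2% H2O, 0 °C to rt; aq. NaHCO3 work-up
Reagents that add atoms: none
Why: Acid cleaves the silyl ether first, then protodesilylates the vinylsilane by ipso protonation at C9 (β-silyl-stabilised tertiary cation at C8) and loss of silicon, which returns C8=C9 in place; the ester and the trans fusion are inert.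

Step 12
Reactants: 17 6α-[4-(benzyloxy)benzoyloxy]-1β,8-dimethyl-5αH-bicyclo[5.3.0]dec-8-en-4β-ol
Product: 18 6α-[4-(benzyloxy)benzoyloxy]-1β,8-dimethyl-5αH-bicyclo[5.3.0]dec-8-en-4-one
Conditions: Dess–Martin periodinane (1.5 equiv), NaHCO3, CH2Cl2, 0 °C to rt
Reagents that add atoms: none
Why: Neutral oxidation of a secondary alcohol; base is avoided because C5–H is now α to a ketone and β to a carboxylate, and the ketone is used without delay.

Step 13
Reactants: 18 6α-[4-(benzyloxy)benzoyloxy]-1β,8-dimethyl-5αH-bicyclo[5.3.0]dec-8-en-4-one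
Product: 19 6α-[4-(benzyloxy)benzoyloxy]-4α-isopropyl-1β,8-dimethyl-5αH-bicyclo[5.3.0]dec-8-en-4β-ol
Conditions: CeCl3 (anhydrous, 3 equiv), (CH3)2CHMgCl (3 equiv), THF, −78 °C, 1 h; then 18, −78 °C; aq. NH4Cl
Reagents that add atoms: isopropylmagnesium chloride, CC(C)[Mg]Cl
Why: Organocerium 1,2-addition; in the trans-fused cyclopentanone the axial 1β-methyl is 1,3 to C4 and blocks the β face, so the bulky nucleophile should enter from the α face (4α-isopropyl, 4β-OH), while the low basicity of the cerium reagent disfavours enolisation and ester attack at −78 °C.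

Step 14
Reactants: 19 6α-[4-(benzyloxy)benzoyloxy]-4α-isopropyl-1β,8-dimethyl-5αH-bicyclo[5.3.0]dec-8-en-4β-ol
Product: 20 6α-[4-(benzyloxy)benzoyloxy]-4α-isopropyl-1β,8-dimethyl-5αH-bicyclo[5.3.0]dec-8-ene-4β,7-diol
Conditions: SeO2 (0.5 equiv), t-BuOOH (3 equiv), CH2Cl2, rt
Reagents that add atoms: selenium dioxide, O=[Se]=O; tert-butyl hydroperoxide, CC(C)(C)OO
Why: Riley allylic oxidation; the ene step bonds selenium to the less substituted C9 and removes a hydrogen from the ring CH2 on the more substituted side (C7, preferred over the methyl; C10 is not addressed by this mechanism), and the [2,3] shift returns C8=C9 with oxygen on C7, whose configuration is irrelevant.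

Step 15
Reactants: 20 6α-[4-(benzyloxy)benzoyloxy]-4α-isopropyl-1β,8-dimethyl-5αH-bicyclo[5.3.0]dec-8-ene-4β,7-diol
Product: 21 6α-[4-(benzyloxy)benzoyloxy]-4β-hydroxy-4α-isopropyl-1β,8-dimethyl-5αH-bicyclo[5.3.0]dec-8-en-7-one
Conditions: Dess–Martin periodinane (1.5 equiv), NaHCO3, CH2Cl2, 0 °C to rt
Reagents that add atoms: none
Why: Oxidation of the secondary allylic alcohol to the enone; the tertiary C4 hydroxyl cannot react, and the equatorial 6α-ester is expected to be the stable configuration next to the new ketone.

Step 16
Reactants: 21 6α-[4-(benzyloxy)benzoyloxy]-4β-hydroxy-4α-isopropyl-1β,8-dimethyl-5αH-bicyclo[5.3.0]dec-8-en-7-one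
Product: 22 6α-[4-(benzyloxy)benzoyloxy]-4β,8α,9α-trihydroxy-4α-isopropyl-1β,8β-dimethyl-5αH-bicyclo[5.3.0]decan-7-one
Conditions: OsO4 (5 mol%), N-methylmorpholine N-oxide (2 equiv), citric acid (1 equiv), t-BuOH/H2O (1:1), rt
Reagents that add atoms: osmium tetroxide, O=[Os](=O)(=O)=O; N-methylmorpholine N-oxide, C[N+]1([O-])CCOCC1; water, O
Why: Catalytic syn dihydroxylation of an enone; OsO4 should approach the α face, anti to the axial 1β-methyl that is 1,3 to C9 (the 6α-ester is equatorial), giving 8α-OH, 8β-CH3 and 9α-OH in one event, and the slightly acidic medium speeds turnover and protects the α-ketol and ester.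

Step 17
Reactants: 22 6α-[4-(benzyloxy)benzoyloxy]-4β,8α,9α-trihydroxy-4α-isopropyl-1β,8β-dimethyl-5αH-bicyclo[5.3.0]decan-7-one
Product: 23 4β,8α,9α-trihydroxy-6α-(4-hydroxybenzoyloxy)-4α-isopropyl-1β,8β-dimethyl-5αH-bicyclo[5.3.0]decan-7-one (CNP0241001.1)
Conditions: H2 (1 atm), Pd/C (10 wt%), ethyl acetate, rt
Reagents that add atoms: none
Why: Hydrogenolysis of the benzyl aryl ether under neutral conditions; no alkene remains, and the ketone, esters and alcohols are inert.

## Compound list

1 | 3-methylcyclopent-2-en-1-one | CC1=CC(=O)CC1 | starting material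
2 | 2-iodo-3-methylcyclopent-2-en-1-one | CC1=C(I)C(=O)CC1 | intermediate
3 | (R)-2-iodo-3-methylcyclopent-2-en-1-ol | O[C@@H]1CCC(C)=C1I | intermediate
4 | potassium vinyltrifluoroborate | C=C[B-](F)(F)F.[K+] | starting material
5 | (R)-3-methyl-2-vinylcyclopent-2-en-1-ol | O[C@@H]1CCC(C)=C1C=C | intermediate
6 | (1R,2R,5R)-5-methyl-1-vinylbicyclo[3.1.0]hexan-2-ol (hydroxyl cis to the cyclopropane CH2) | O[C@@H]1CC[C@]2(C)C[C@]12C=C | intermediate
7 | (1R,5R)-5-methyl-1-vinylbicyclo[3.1.0]hexan-2-one | O=C1CC[C@]2(C)C[C@]12C=C | intermediate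
8 | 1-(trimethylsilyl)propyne | CC#C[Si](C)(C)C | starting material
9 | (3aR)-3a,6-dimethyl-5-(trimethylsilyl)-3,3a,4,7-tetrahydroazulen-1(2H)-one (C4 ketone, C5=C6, C8=C9, 1β-CH3, 8-CH3, 9-SiMe3) | O=C1CC[C@]2(C)CC([Si](C)(C)C)=C(C)CC=C12 | intermediate
10 | (1S,3aR)-3a,6-dimethyl-5-(trimethylsilyl)-1,2,3,3a,4,7-hexahydroazulen-1-ol (4β-alcohol, 4S) | O[C@H]1CC[C@]2(C)CC([Si](C)(C)C)=C(C)CC=C12 | intermediate
11 | 4β-(triethylsilyloxy)-1β,8-dimethyl-9-(trimethylsilyl)bicyclo[5.3.0]deca-5,8-diene | CC[Si](CC)(CC)O[C@H]1CC[C@]2(C)CC([Si](C)(C)C)=C(C)CC=C12 | intermediate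
12 | 6α-boryl-4β-(triethylsilyloxy)-1β,8-dimethyl-9-(trimethylsilyl)-5αH-bicyclo[5.3.0]dec-8-ene | CC[Si](CC)(CC)O[C@H]1CC[C@]2(C)CC([Si](C)(C)C)=C(C)C[C@H](B)[C@H]21 | intermediate (not isolated)
13 | 4β-(triethylsilyloxy)-1β,8-dimethyl-9-(trimethylsilyl)-5αH-bicyclo[5.3.0]dec-8-en-6α-ol | CC[Si](CC)(CC)O[C@H]1CC[C@]2(C)CC([Si](C)(C)C)=C(C)C[C@H](O)[C@H]21 | intermediate
14 | 4-(benzyloxy)benzoyl chloride | O=C(Cl)c1ccc(OCc2ccccc2)cc1 | starting material
15 | 6α-[4-(benzyloxy)benzoyloxy]-4β-(triethylsilyloxy)-1β,8-dimethyl-9-(trimethylsilyl)-5αH-bicyclo[5.3.0]dec-8-ene | CC[Si](CC)(CC)O[C@H]1CC[C@]2(C)CC([Si](C)(C)C)=C(C)C[C@H](OC(=O)c3ccc(OCc4ccccc4)cc3)[C@H]21 | intermediate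
16 | 6α-[4-(benzyloxy)benzoyloxy]-1β,8-dimethyl-9-(trimethylsilyl)-5αH-bicyclo[5.3.0]dec-8-en-4β-ol | O[C@H]1CC[C@]2(C)CC([Si](C)(C)C)=C(C)C[C@H](OC(=O)c3ccc(OCc4ccccc4)cc3)[C@H]21 | intermediate (not isolated)
17 | 6α-[4-(benzyloxy)benzoyloxy]-1β,8-dimethyl-5αH-bicyclo[5.3.0]dec-8-en-4β-ol | O[C@H]1CC[C@]2(C)CC=C(C)C[C@H](OC(=O)c3ccc(OCc4ccccc4)cc3)[C@H]21 | intermediate
18 | 6α-[4-(benzyloxy)benzoyloxy]-1β,8-dimethyl-5αH-bicyclo[5.3.0]dec-8-en-4-one | O=C1CC[C@]2(C)CC=C(C)C[C@H](OC(=O)c3ccc(OCc4ccccc4)cc3)[C@H]21 | intermediate
19 | 6α-[4-(benzyloxy)benzoyloxy]-4α-isopropyl-1β,8-dimethyl-5αH-bicyclo[5.3.0]dec-8-en-4β-ol | CC(C)[C@]1(O)CC[C@]2(C)CC=C(C)C[C@H](OC(=O)c3ccc(OCc4ccccc4)cc3)[C@H]21 | intermediate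
20 | 6α-[4-(benzyloxy)benzoyloxy]-4α-isopropyl-1β,8-dimethyl-5αH-bicyclo[5.3.0]dec-8-ene-4β,7-diol (C7 configuration open, removed in step 15) | CC(C)[C@]1(O)CC[C@]2(C)CC=C(C)C(O)[C@H](OC(=O)c3ccc(OCc4ccccc4)cc3)[C@H]21 | intermediate
21 | 6α-[4-(benzyloxy)benzoyloxy]-4β-hydroxy-4α-isopropyl-1β,8-dimethyl-5αH-bicyclo[5.3.0]dec-8-en-7-one | CC(C)[C@]1(O)CC[C@]2(C)CC=C(C)C(=O)[C@H](OC(=O)c3ccc(OCc4ccccc4)cc3)[C@H]21 | intermediate
22 | 6α-[4-(benzyloxy)benzoyloxy]-4β,8α,9α-trihydroxy-4α-isopropyl-1β,8β-dimethyl-5αH-bicyclo[5.3.0]decan-7-one | CC(C)[C@]1(O)CC[C@]2(C)C[C@H](O)[C@](C)(O)C(=O)[C@H](OC(=O)c3ccc(OCc4ccccc4)cc3)[C@H]21 | intermediate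
23 | 4β,8α,9α-trihydroxy-6α-(4-hydroxybenzoyloxy)-4α-isopropyl-1β,8β-dimethyl-5αH-bicyclo[5.3.0]decan-7-one, (1R,4R,5S,6R,8S,9S) in the locants used here | CC(C)[C@]1(O)CC[C@]2(C)C[C@H](O)[C@](C)(O)C(=O)[C@H](OC(=O)c3ccc(O)cc3)[C@H]21 | target

## Step count and least certain steps

Total: 17 steps. Longest linear sequence: 17 steps (1 to 23); 4, 8 and 14 enter as purchased reagents.

Step 6 (key step). The most likely failure is slow alkyne insertion: the rhodacycle from an acyl-substituted cyclopropane can rest as an oxygen-bound rhodium dienolate, so that alkyne oligomerisation or ring-opening isomerisation of the ketone consumes material. The orientation of the alkyne could also erode. The fallback removes the acyl group from the cyclopropane and keeps the same bond formation. It sets out from 6: silylation (Et3SiCl, imidazole) should give triethylsilyl ether F1. The same rhodium-catalysed reaction with 8 should give silylated cycloadduct F2. Bu4NF should release 4α-alcohol F3 (the C4 epimer of 10), and MnO2 oxidation returns to the route at 9.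

Step 13. The most likely failure is enolisation of 18 towards C5 followed by β-elimination of the C6 carboxylate, which regenerates a C5=C6 enone. Attack on the aryl ester or reduction by β-hydride transfer are further possibilities. The fallback keeps oxygen at C6 as a silyl ether during the addition and acylates afterwards. It sets out from 13: t-BuMe2SiOSO2CF3 and 2,6-lutidine should give bis-silyl ether F4. Pyridinium p-toluenesulfonate in MeOH should cleave only the triethylsilyl group to give alcohol F5. Dess–Martin oxidation should give silyloxy ketone F6, and the organocerium addition of step 13 should give tertiary alcohol F7. Wet CF3CO2H in CH2Cl2 should remove both remaining silicon groups to give diol F8. Acylation of its only secondary hydroxyl with 14 returns to the route at 19.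

Step 14. The most likely failure is oxidation of the C8 methyl group, or a sluggish ene step because C7 is flanked by the acyloxy-bearing C6. The fallback builds the C7 oxygen by a carbonyl transposition with unambiguous regiochemistry. It sets out from 19: hydroboration–oxidation (BH3·THF; NaBO3) should place oxygen at C9 to give 9-alcohol F9. Dess–Martin oxidation should give 9-ketone F10. Dehydrogenation with 2-iodoxybenzoic acid can only run towards C8, because C10 has no β-hydrogen on C1, and should give 7-en-9-one F11. Epoxidation with t-BuOOH and 1,8-diazabicyclo[5.4.0]undec-7-ene should give epoxy ketone F12. Wharton transposition (N2H4·H2O, AcOH, MeOH) moves the alkene to C8=C9 and leaves the hydroxyl on C7, returning to the route at 20.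

Step 4. The most likely failure is over-reaction at the vinyl group, or zinc-halide-induced opening of the acid-sensitive vinylcyclopropyl carbinol. The fallback carries the vinyl group as an alkyne, which zinc carbenoids do not attack. It sets out from 3: Sonogashira coupling with trimethylsilylacetylene (PdCl2(PPh3)2, CuI, Et3N) should give enyne F13. The directed Simmons–Smith reaction should give alkynylcyclopropane F14. K2CO3 in MeOH should give terminal alkyne F15. Semihydrogenation (H2, Pd/CaCO3 poisoned with Pb(OAc)2, quinoline) returns to the route at 6.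

## Further compounds

F1 | step 6 | triethylsilyl ether of 6 (configuration of 6 retained) | CC[Si](CC)(CC)O[C@@H]1CC[C@]2(C)C[C@]12C=C
F2 | step 6 | 4α-(triethylsilyloxy)-1β,8-dimethyl-9-(trimethylsilyl)bicyclo[5.3.0]deca-5,8-diene | CC[Si](CC)(CC)O[C@@H]1CC[C@]2(C)CC([Si](C)(C)C)=C(C)CC=C12
F3 | step 6 | 1β,8-dimethyl-9-(trimethylsilyl)bicyclo[5.3.0]deca-5,8-dien-4α-ol (C4 epimer of 10) | O[C@@H]1CC[C@]2(C)CC([Si](C)(C)C)=C(C)CC=C12
F4 | step 13 | 6α-(tert-butyldimethylsilyloxy)-4β-(triethylsilyloxy)-1β,8-dimethyl-9-(trimethylsilyl)-5αH-bicyclo[5.3.0]dec-8-ene | CC[Si](CC)(CC)O[C@H]1CC[C@]2(C)CC([Si](C)(C)C)=C(C)C[C@H](O[Si](C)(C)C(C)(C)C)[C@H]21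
F5 | step 13 | 6α-(tert-butyldimethylsilyloxy)-1β,8-dimethyl-9-(trimethylsilyl)-5αH-bicyclo[5.3.0]dec-8-en-4β-ol | O[C@H]1CC[C@]2(C)CC([Si](C)(C)C)=C(C)C[C@H](O[Si](C)(C)C(C)(C)C)[C@H]21
F6 | step 13 | 6α-(tert-butyldimethylsilyloxy)-1β,8-dimethyl-9-(trimethylsilyl)-5αH-bicyclo[5.3.0]dec-8-en-4-one | O=C1CC[C@]2(C)CC([Si](C)(C)C)=C(C)C[C@H](O[Si](C)(C)C(C)(C)C)[C@H]21
F7 | step 13 | 6α-(tert-butyldimethylsilyloxy)-4α-isopropyl-1β,8-dimethyl-9-(trimethylsilyl)-5αH-bicyclo[5.3.0]dec-8-en-4β-ol | CC(C)[C@]1(O)CC[C@]2(C)CC([Si](C)(C)C)=C(C)C[C@H](O[Si](C)(C)C(C)(C)C)[C@H]21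
F8 | step 13 | 4α-isopropyl-1β,8-dimethyl-5αH-bicyclo[5.3.0]dec-8-ene-4β,6α-diol | CC(C)[C@]1(O)CC[C@]2(C)CC=C(C)C[C@H](O)[C@H]21
F9 | step 14 | 6α-[4-(benzyloxy)benzoyloxy]-4α-isopropyl-1β,8-dimethyl-5αH-bicyclo[5.3.0]decane-4β,9-diol (C8 and C9 configurations immaterial) | CC(C)[C@]1(O)CC[C@]2(C)CC(O)C(C)C[C@H](OC(=O)c3ccc(OCc4ccccc4)cc3)[C@H]21
F10 | step 14 | 6α-[4-(benzyloxy)benzoyloxy]-4β-hydroxy-4α-isopropyl-1β,8-dimethyl-5αH-bicyclo[5.3.0]decan-9-one (C8 configuration immaterial) | CC(C)[C@]1(O)CC[C@]2(C)CC(=O)C(C)C[C@H](OC(=O)c3ccc(OCc4ccccc4)cc3)[C@H]21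
F11 | step 14 | 6α-[4-(benzyloxy)benzoyloxy]-4β-hydroxy-4α-isopropyl-1β,8-dimethyl-5αH-bicyclo[5.3.0]dec-7-en-9-one | CC(C)[C@]1(O)CC[C@]2(C)CC(=O)C(C)=C[C@H](OC(=O)c3ccc(OCc4ccccc4)cc3)[C@H]21
F12 | step 14 | 6α-[4-(benzyloxy)benzoyloxy]-7,8-epoxy-4β-hydroxy-4α-isopropyl-1β,8-dimethyl-5αH-bicyclo[5.3.0]decan-9-one (epoxide face immaterial) | CC(C)[C@]1(O)CC[C@]2(C)CC(=O)C3(C)OC3[C@H](OC(=O)c4ccc(OCc5ccccc5)cc4)[C@H]21
F13 | step 4 | (R)-3-methyl-2-[(trimethylsilyl)ethynyl]cyclopent-2-en-1-ol | O[C@@H]1CCC(C)=C1C#C[Si](C)(C)C
F14 | step 4 | 5-methyl-1-[(trimethylsilyl)ethynyl]bicyclo[3.1.0]hexan-2-ol (configured as 6, hydroxyl cis to the cyclopropane CH2) | O[C@@H]1CC[C@]2(C)C[C@]12C#C[Si](C)(C)C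
F15 | step 4 | 1-ethynyl-5-methylbicyclo[3.1.0]hexan-2-ol (configured as 6) | O[C@@H]1CC[C@]2(C)C[C@]12C#C
A1 | alternative 1 | ethyl 6-(tert-butyldimethylsilyloxy)-3-[2-(tert-butyldimethylsilyloxy)ethyl]-2-diazo-3,7-dimethyloctanoate (configured as required for A2) | CCOC(=O)C(=[N+]=[N-])[C@@](C)(CCO[Si](C)(C)C(C)(C)C)CC[C@@H](O[Si](C)(C)C(C)(C)C)C(C)C
A2 | alternative 1 | cyclopentane with C4 tertiary silyl ether, C5 ethyl ester and quaternary C1 | CC(C)[C@]1(O[Si](C)(C)C(C)(C)C)CC[C@](C)(CCO[Si](C)(C)C(C)(C)C)[C@H]1C(=O)OCC
A3 | alternative 2 | 3-allylcyclopent-2-en-1-one | C=CCC1=CC(=O)CC1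
A4 | alternative 2 | ethyl glyoxylate | CCOC(=O)C=O
A5 | alternative 2 | trans-2,3-disubstituted cyclopentanone with C1 methyl and allyl and the C6 hydroxy ester | O=C1CC[C@](C)(CC=C)[C@H]1[C@@H](O)C(=O)OCC
A6 | alternative 3 | decalin hydroxy mesylate: tertiary carbinol at the future C6, mesylate at the future C5, triethylsilyl-protected isopropyl carbinol at C4 (carbinol configuration at C6 left open) | CC(C)[C@]1(O[Si](CC)(CC)CC)CC[C@]2(C)CC=C(C)CC2(O)[C@H]1OS(C)(=O)=O
A7 | alternative 3 | trans-fused 6-oxo-hydroazulene with C8=C9 alkene and C4 triethylsilyl ether | CC(C)[C@]1(O[Si](CC)(CC)CC)CC[C@]2(C)CC=C(C)CC(=O)[C@H]21
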